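## Retrosynthetic overview

1. The target is read as (14S)-8α,14,15-trihydroxylabd-13(16)-en-19-oic acid. Late disconnections: C19 CO2H from CH2OH, 8α-OH from the C7=C8 olefin (epoxide, then hydride), and the side chain by a C11–C12 allyl–alkyl coupling of a C11 borane with a D-glycerate-derived 2-substituted allyl bromide.
2. Ring A is closed onto a ring B cyclohexenone in one radical–polar annulation that forms C3–C4 and C1–C2, with vinyltriphenylphosphonium bromide as the C2–C3 unit.
3. Enabling feature: C1 and C4 sit on the adjacent ring B carbons C10 and C5. C4 is quaternary and carries the oxygenated C19, so a 2-methyloxiranyl group on C5 can release it as a tertiary β-oxy radical; C1 sits on the quaternary C10 as a non-enolisable aldehyde that can accept an ylide.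
4. Ring B is (R)-carvone, which supplies the C5 configuration, the C8 methyl, the C7=C8 bond and the C9 carbonyl; its α′-carbon becomes the quaternary C10. Ring order: B from the chiral pool, then A in the key step.

Key step: step 5

Remark: labdane numbering is used for all compounds; the SMILES is read as 4α-methyl/4β-carboxyl (C19), 5α-H, 8α-OH/8β-methyl, 9α-H, 10β-methyl and 14S.

## Route

Step 1
Reactants: 1 (R)-(−)-carvone
Product: 3 (5R,6S)-2,6-dimethyl-5-(prop-1-en-2-yl)cyclohex-2-en-1-one, via lithium enolate 2 (not isolated)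
Conditions: LiN(i-Pr)2 (1.1 equiv), THF, −78 °C; MeI, −78 → 0 °C
Reagents that add atoms: iodomethane, CI
Why: Kinetic α′-deprotonation of the enone and C-methylation of the cross-conjugated enolate (enolate alkylation) should install the future C10 methyl mainly trans to the isopropenyl group; this centre is planarised again in step 2, so its ratio does not matter.

Step 2
Reactants: 3 (5R,6S)-2,6-dimethyl-5-(prop-1-en-2-yl)cyclohex-2-en-1-one
Product: 5 (5S,6R)-6-(hydroxymethyl)-2,6-dimethyl-5-(prop-1-en-2-yl)cyclohex-2-en-1-one, via lithium enolate 4 (not isolated)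
Conditions: LiN(i-Pr)2 (1.2 equiv), THF, −78 °C; CH2O gas (cracked paraformaldehyde), −78 °C; H2O
Reagents that add atoms: formaldehyde, C=O
Why: Aldol addition of the tetrasubstituted enolate to formaldehyde should occur on the face anti to the neighbouring isopropenyl group at C5, setting the quaternary C10 with the methyl cis and the CH2OH (C1) trans to the C5 substituent, as in second alkylations of 6-methylcarvone.

Step 3
Reactants: 5 (5S,6R)-6-(hydroxymethyl)-2,6-dimethyl-5-(prop-1-en-2-yl)cyclohex-2-en-1-one
Product: 6 (1R,6S)-1,3-dimethyl-2-oxo-6-(prop-1-en-2-yl)cyclohex-3-ene-1-carbaldehyde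
Conditions: Dess–Martin periodinane, CH2Cl2, 0 °C → rt
Reagents that add atoms: none
Why: Dess–Martin oxidation of the neopentyl primary alcohol should give the non-enolisable C1 aldehyde under near-neutral conditions that avoid retro-aldol cleavage.

Step 4
Reactants: 6 (1R,6S)-1,3-dimethyl-2-oxo-6-(prop-1-en-2-yl)cyclohex-3-ene-1-carbaldehyde
Product: 7 (1R,6R)-1,3-dimethyl-6-(2-methyloxiran-2-yl)-2-oxocyclohex-3-ene-1-carbaldehyde (both oxirane epimers)
Conditions: dimethyldioxirane (1.1 equiv) in acetone, −20 → 0 °C
Reagents that add atoms: dimethyldioxirane, CC1(C)OO1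
Why: Neutral oxygen transfer from the dioxirane should epoxidise the electron-rich 1,1-disubstituted olefin in preference to the electron-poor enone C=C and without Baeyer–Villiger attack on the aldehyde; the epimer ratio at C4 is irrelevant because C4 becomes a planar radical in step 5.

Step 5
Reactants: 7 (1R,6R)-1,3-dimethyl-6-(2-methyloxiran-2-yl)-2-oxocyclohex-3-ene-1-carbaldehyde; 8 vinyltriphenylphosphonium bromide (Schweizer reagent)
Product: 10 (4aS,5S,8aS)-5-(hydroxymethyl)-2,5,8a-trimethyl-4a,5,6,8a-tetrahydronaphthalen-1(4H)-one, via phosphonium ylide 9 (not isolated)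
Conditions: Cp2TiCl2 (2.5 equiv), Zn dust, THF, rt (gives Cp2TiCl); added over 2 h to 7 and 8 (3 equiv) in THF/CH2Cl2, 0 °C → rt; aq. NaH2PO4
Reagents that add atoms: none
Why: Proposed new method: Cp2TiCl (trivalent titanium) opens the strained C4–C19 oxirane of either epimer by electron transfer to give the tertiary C4 radical with O19 on tetravalent titanium, this nucleophilic radical adds to the terminal carbon of the cationic vinylphosphonium salt 8 (C3–C4 bond, Giese addition), a second Cp2TiCl reduces the electrophilic α-phosphonio radical to the ylide 9, and 9 closes ring A by intramolecular Wittig olefination of the C1 aldehyde (C1=C2 bond). The closest known reaction types are the Nugent–RajanBabu reductive epoxide opening with Giese trapping by acrylates and the photoredox three-component olefination in which an alkyl radical, a vinylphosphonium salt and an aldehyde give an alkene by radical addition, reduction to the ylide and Wittig reaction; joining the two halves in one ring-forming event is the untested part. Ring A is the only ring closed, as a six-membered ring by attack of the C2 ylide carbon on the exocyclic C1 carbonyl (6-exo with respect to the C=O), and the ring allows only the cis olefin. The only new stereocentre, C4, is set in the radical addition: with the quaternary C10 perpendicular to the radical plane and the C5–H next to the bulky CH2O[Ti] arm, 8 should approach anti to C10, which places C19 cis to the C10 methyl (4β) after ring closure, and a titanium hemiacetal between O19 and C1 would lead to the same face by equatorial attack away from the axial C10 methyl; the trans ring fusion is already fixed by C5 and C10. The step needs the radical to be trapped by 8 before it is reduced or loses a β-hydrogen to a second Cp2TiCl (excess 8 and slow addition of Cp2TiCl should secure this) and the ylide to choose the aldehyde over the hindered conjugated C9 ketone, which is the normal order of Wittig reactivity.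

Step 6
Reactants: 10 (4aS,5S,8aS)-5-(hydroxymethyl)-2,5,8a-trimethyl-4a,5,6,8a-tetrahydronaphthalen-1(4H)-one
Product: 11 (4aS,5S,8aS)-5-(hydroxymethyl)-2,5,8a-trimethyl-4a,5,6,7,8,8a-hexahydronaphthalen-1(4H)-one
Conditions: H2 (1 atm), RhCl(PPh3)3 (5 mol %), benzene/EtOH, rt
Reagents that add atoms: none
Why: Homogeneous hydrogenation with RhCl(PPh3)3 should reduce the cis-disubstituted C1=C2 olefin and leave the trisubstituted, conjugated C7=C8 bond, as in the selective hydrogenation of carvone to carvotanacetone.

Step 7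
Reactants: 11 (4aS,5S,8aS)-5-(hydroxymethyl)-2,5,8a-trimethyl-4a,5,6,7,8,8a-hexahydronaphthalen-1(4H)-one
Product: 12 [(1S,4aS,8aR)-1,4a,6-trimethyl-5-methylidene-1,2,3,4,4a,5,8,8a-octahydronaphthalen-1-yl]methanol
Conditions: Ph3PCH3Br (3.0 equiv), KOt-Bu (2.9 equiv), toluene, 80 °C
Reagents that add atoms: methyltriphenylphosphonium bromide, C[P+](c1ccccc1)(c1ccccc1)c1ccccc1.[Br-]
Why: Wittig methylenation of the hindered C9 carbonyl under forcing conditions should give the C9=C11/C7=C8 diene; one equivalent of ylide is consumed by the free C19 hydroxyl and no free alkoxide base is left to deconjugate the enone.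

Step 8
Reactants: 13 methyl (R)-2,2-dimethyl-1,3-dioxolane-4-carboxylate
Product: 15 (S)-2,2-dimethyl-4-[3-(trimethylsilyl)prop-1-en-2-yl]-1,3-dioxolane, via bis(silylmethyl)carbinol 14 (not isolated)
Conditions: Me3SiCH2MgCl (3 equiv), CeCl3, THF, −78 °C → rt; then silica gel, CH2Cl2, rt
Reagents that add atoms: (trimethylsilyl)methylmagnesium chloride, C[Si](C)(C)C[Mg]Cl
Why: Double addition of the cerium-modified Grignard reagent to the ester followed by Peterson elimination of one β-silyl arm should give the 2-substituted allylsilane; CeCl3 suppresses enolisation of the intermediate α-alkoxy ketone, so the chiral-pool centre (C14) is kept.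

Step 9
Reactants: 15 (S)-2,2-dimethyl-4-[3-(trimethylsilyl)prop-1-en-2-yl]-1,3-dioxolane
Product: 16 (S)-4-(3-bromoprop-1-en-2-yl)-2,2-dimethyl-1,3-dioxolane
Conditions: N-bromosuccinimide, CH2Cl2, −78 → 0 °C
Reagents that add atoms: N-bromosuccinimide, O=C1CCC(=O)N1Br
Why: Electrophilic bromodesilylation of the allylsilane (SE2′) should give the 2-substituted allyl bromide without touching the stereocentre.

Step 10
Reactants: 12 [(1S,4aS,8aR)-1,4a,6-trimethyl-5-methylidene-1,2,3,4,4a,5,8,8a-octahydronaphthalen-1-yl]methanol; 16 (S)-4-(3-bromoprop-1-en-2-yl)-2,2-dimethyl-1,3-dioxolane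
Product: 18 (14S)-14,15-O-isopropylidenelabda-7,13(16)-diene-14,15,19-triol, via alkylborane 17 (not isolated)
Conditions: 9-BBN (2.2 equiv), THF, 0 °C → rt; then KOt-Bu, CuOAc (10 mol %), 16, THF, rt → 50 °C; H2O
Reagents that add atoms: none
Why: 9-BBN should add to the exocyclic C9=C11 bond of the diene with boron on C11 and hydrogen delivered to C9 from the α face, anti to the axial C10 methyl (sets 9α-H), and the primary alkylborane is then joined to the allylic bromide by the copper-catalysed allyl–alkyl coupling of alkyl-9-BBN reagents; SN2 and SN2′ attack give the same product because the allyl unit is 2-substituted.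

Step 11
Reactants: 18 (14S)-14,15-O-isopropylidenelabda-7,13(16)-diene-14,15,19-triol
Product: 19 (14S)-7α,8α-epoxy-14,15-O-isopropylidenelabd-13(16)-ene-14,15,19-triol
Conditions: 3-chloroperbenzoic acid (1.05 equiv), CH2Cl2, −20 → 0 °C
Reagents that add atoms: 3-chloroperbenzoic acid, OOC(=O)c1cccc(Cl)c1
Why: Prilezhaev epoxidation should take the trisubstituted ring olefin faster than the 1,1-disubstituted side-chain olefin, which is deactivated by its allylic oxygen, and from the α face, away from the axial C10 methyl and the C9 side chain.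

Step 12
Reactants: 19 (14S)-7α,8α-epoxy-14,15-O-isopropylidenelabd-13(16)-ene-14,15,19-triol
Product: 20 (14S)-14,15-O-isopropylidenelabd-13(16)-ene-8α,14,15,19-tetrol
Conditions: LiEt3BH, THF, 0 °C → 50 °C; H2O
Reagents that add atoms: none
Why: SN2 hydride opening of the trisubstituted epoxide at the secondary C7 should leave the oxygen on C8 in its α orientation, giving the 8α tertiary alcohol with the 8β methyl.

Step 13
Reactants: 20 (14S)-14,15-O-isopropylidenelabd-13(16)-ene-8α,14,15,19-tetrol
Product: 21 (14S)-8α-hydroxy-14,15-isopropylidenedioxylabd-13(16)-en-19-al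
Conditions: Dess–Martin periodinane, CH2Cl2, 0 °C → rt
Reagents that add atoms: none
Why: Dess–Martin oxidation should convert the only primary alcohol (C19) into the aldehyde while the tertiary C8 alcohol cannot be oxidised.

Step 14
Reactants: 21 (14S)-8α-hydroxy-14,15-isopropylidenedioxylabd-13(16)-en-19-al
Product: 22 (14S)-8α-hydroxy-14,15-isopropylidenedioxylabd-13(16)-en-19-oic acid
Conditions: NaClO2, NaH2PO4, 2-methyl-2-butene, t-BuOH/H2O, rt
Reagents that add atoms: sodium chlorite, [Na+].[O-]Cl=O
Why: Pinnick oxidation should convert the hindered axial aldehyde into the acid, with 2-methyl-2-butene scavenging hypochlorous acid so that the 1,1-disubstituted olefin is spared.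

Step 15
Reactants: 22 (14S)-8α-hydroxy-14,15-isopropylidenedioxylabd-13(16)-en-19-oic acid
Product: 23 (14S)-8α,14,15-trihydroxylabd-13(16)-en-19-oic acid (CNP0216809.1)
Conditions: AcOH/H2O/THF (3:1:1), 40 °C
Reagents that add atoms: none
Why: Mild acid hydrolysis of the acetonide should free the 14,15-diol without dehydrating the tertiary C8 alcohol.

## Compound list

1 | (R)-(−)-carvone | C=C(C)[C@@H]1CC=C(C)C(=O)C1 | starting material
2 | lithium enolate of 1 (cross-conjugated, C9–O–Li, C9=C10) | C=C(C)[C@@H]1CC=C(C)C(O[Li])=C1 | intermediate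
3 | (5R,6S)-2,6-dimethyl-5-(prop-1-en-2-yl)cyclohex-2-en-1-one (trans-6-methylcarvone) | C=C(C)[C@@H]1CC=C(C)C(=O)[C@H]1C | intermediate
4 | lithium enolate of 3 | C=C(C)[C@@H]1CC=C(C)C(O[Li])=C1C | intermediate
5 | (5S,6R)-6-(hydroxymethyl)-2,6-dimethyl-5-(prop-1-en-2-yl)cyclohex-2-en-1-one (CH2OH trans to isopropenyl) | C=C(C)[C@@H]1CC=C(C)C(=O)[C@@]1(C)CO | intermediate
6 | (1R,6S)-1,3-dimethyl-2-oxo-6-(prop-1-en-2-yl)cyclohex-3-ene-1-carbaldehyde | C=C(C)[C@@H]1CC=C(C)C(=O)[C@@]1(C)C=O | intermediate
7 | (1R,6R)-1,3-dimethyl-6-(2-methyloxiran-2-yl)-2-oxocyclohex-3-ene-1-carbaldehyde (about 1:1 at the oxirane carbon, both used) | CC1(CO1)[C@@H]2CC=C(C)C(=O)[C@@]2(C)C=O | intermediate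
8 | vinyltriphenylphosphonium bromide | C=C[P+](c1ccccc1)(c1ccccc1)c1ccccc1.[Br-] | starting material
9 | phosphonium ylide at C2 with O19 as chlorotitanocene alkoxide (C3–C4 bond made, ring A still open) | C(=P(c1ccccc1)(c1ccccc1)c1ccccc1)C[C@](C)(CO[Ti](Cl)(C1C=CC=C1)C1C=CC=C1)[C@@H]1CC=C(C)C(=O)[C@@]1(C)C=O | intermediate
10 | (4aS,5S,8aS)-5-(hydroxymethyl)-2,5,8a-trimethyl-4a,5,6,8a-tetrahydronaphthalen-1(4H)-one (9-oxo, C1=C2, C7=C8, 4α-Me, 4β-CH2OH, 5α-H, 10β-Me) | O=C1[C@@]2(C)C=CC[C@](C)(CO)[C@@H]2CC=C1C | intermediate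
11 | (4aS,5S,8aS)-5-(hydroxymethyl)-2,5,8a-trimethyl-4a,5,6,7,8,8a-hexahydronaphthalen-1(4H)-one | O=C1[C@@]2(C)CCC[C@](C)(CO)[C@@H]2CC=C1C | intermediate
12 | [(1S,4aS,8aR)-1,4a,6-trimethyl-5-methylidene-1,2,3,4,4a,5,8,8a-octahydronaphthalen-1-yl]methanol (C9=C11 and C7=C8 diene, 19-OH) | C=C1[C@@]2(C)CCC[C@](C)(CO)[C@@H]2CC=C1C | intermediate
13 | methyl (R)-2,2-dimethyl-1,3-dioxolane-4-carboxylate | COC(=O)[C@H]1COC(C)(C)O1 | starting material
14 | 2-[(4R)-2,2-dimethyl-1,3-dioxolan-4-yl]-1,3-bis(trimethylsilyl)propan-2-ol | C[Si](C)(C)CC(O)(C[Si](C)(C)C)[C@H]1COC(C)(C)O1 | intermediate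
15 | (S)-2,2-dimethyl-4-[3-(trimethylsilyl)prop-1-en-2-yl]-1,3-dioxolane | C=C(C[Si](C)(C)C)[C@H]1COC(C)(C)O1 | intermediate
16 | (S)-4-(3-bromoprop-1-en-2-yl)-2,2-dimethyl-1,3-dioxolane | C=C(CBr)[C@H]1COC(C)(C)O1 | intermediate
17 | C11 B-alkyl-9-BBN adduct of 12 (9α-H, O19 as 9-BBN borinate) | C1CCC2CCCC1B2C[C@@H]1[C@@]2(C)CCC[C@](C)(COB3C4CCCC3CCC4)[C@@H]2CC=C1C | intermediate
18 | (14S)-14,15-O-isopropylidenelabda-7,13(16)-diene-14,15,19-triol | C=C(CC[C@@H]1[C@@]2(C)CCC[C@](C)(CO)[C@@H]2CC=C1C)[C@H]1COC(C)(C)O1 | intermediate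
19 | (14S)-7α,8α-epoxy-14,15-O-isopropylidenelabd-13(16)-ene-14,15,19-triol | C=C(CC[C@@H]1[C@@]2(C)CCC[C@](C)(CO)[C@@H]2C[C@@H]3[C@@]1(C)O3)[C@H]1COC(C)(C)O1 | intermediate
20 | (14S)-14,15-O-isopropylidenelabd-13(16)-ene-8α,14,15,19-tetrol | C=C(CC[C@@H]1[C@@]2(C)CCC[C@](C)(CO)[C@@H]2CC[C@@]1(C)O)[C@H]1COC(C)(C)O1 | intermediate
21 | (14S)-8α-hydroxy-14,15-isopropylidenedioxylabd-13(16)-en-19-al | C=C(CC[C@@H]1[C@@]2(C)CCC[C@](C)(C=O)[C@@H]2CC[C@@]1(C)O)[C@H]1COC(C)(C)O1 | intermediate
22 | (14S)-8α-hydroxy-14,15-isopropylidenedioxylabd-13(16)-en-19-oic acid | C=C(CC[C@@H]1[C@@]2(C)CCC[C@](C)(C(=O)O)[C@@H]2CC[C@@]1(C)O)[C@H]1COC(C)(C)O1 | intermediate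
23 | (14S)-8α,14,15-trihydroxylabd-13(16)-en-19-oic acid (CNP0216809.1) | C=C(CC[C@@H]1[C@@]2(C)CCC[C@](C)(C(=O)O)[C@@H]2CC[C@@]1(C)O)[C@H](O)CO | target

## Step count and risks

Total steps: 15. Longest linear sequence: 13 steps (1 → 23 through steps 1–7 and 10–15); steps 8 and 9 make the side-chain fragment.

**Step 5 (proposed new method).** Three processes may defeat it:
- the tertiary C4 radical may be reduced or dehydrogenated by Cp2TiCl faster than it adds to the vinylphosphonium salt;
- the α-phosphonio radical may be quenched to a phosphonium salt instead of the ylide;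
- facial selectivity at C4 may be low.

Fallback with known chemistry, still forming both ring bonds in one operation, sets out from 7 and returns at 10. The oxirane is isomerised with Cp2TiCl in the absence of an acceptor (known β-hydrogen loss of tertiary β-titanoxy radicals to 2-substituted allylic alcohols), and the alkoxide is silylated in the same flask (t-BuMe2SiOTf, 2,6-lutidine) to the allyl silyl ether aldehyde F1. F1 and acrolein are joined by the hydrogen-atom-transfer-initiated radical conjugate addition–aldol annulation (Fe(acac)3, PhSiH3, EtOH/ethylene glycol), which makes C3–C4 by Giese addition of the C4 radical and C1–C2 by aldol closure, giving the β-hydroxy aldehyde F2. Dehydration (MsCl, Et3N, then DBU) gives the enal F3, Tsuji–Wilkinson decarbonylation with RhCl(PPh3)3 gives the silyl ether F4, and n-Bu4NF returns 10.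

**Step 10.** The hindered, β-branched alkylborane may transfer its alkyl group to copper too slowly, so that the allylic bromide is consumed by alkoxide, and imperfect facial selectivity in the hydroboration would erode the C9 configuration. Fallback by a radical rather than an organocopper coupling sets out from 12 and returns at 18. The allyl phenyl sulfone F5 is made from 16 and PhSO2Na in DMF. Diene 12 is hydroborated with catecholborane (N,N-dimethylacetamide as catalyst) to the B-alkylcatecholborane F6. The C11 radical released from F6 under air or di-tert-butyl hyponitrite initiation is allylated by F5 with loss of the sulfonyl radical, giving 18.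

**Step 12.** Hydride has to attack C7 anti to the α oxygen through a twist-boat, so the opening may stall or take place at the wrong carbon, and the epoxidation before it relies on a rate difference between two olefins. Fallback that installs the C8 carbinol before C9 is elaborated sets out from 11 and returns at 20. Mukaiyama-type hydration of the enone (Mn(dpm)3, PhSiH3, O2, i-PrOH; then P(OEt)3), in which hydrogen adds to C7 and oxygen is taken up at C8 from the α face, gives the α-hydroxy ketone F7. Methylenation with the Tebbe reagent Cp2Ti(μ-CH2)(μ-Cl)AlMe2 gives the exocyclic olefin F8. Hydroboration with 9-BBN to the alkylborane F9 and the copper-catalysed coupling with 16 under the conditions of step 10 give 20 directly.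

## Further compounds

F1 | step 5 | (1R,6S)-6-[3-(tert-butyldimethylsilyloxy)prop-1-en-2-yl]-1,3-dimethyl-2-oxocyclohex-3-ene-1-carbaldehyde | C=C(CO[Si](C)(C)C(C)(C)C)[C@@H]1CC=C(C)C(=O)[C@@]1(C)C=O
F2 | step 5 | 1-hydroxy-2-formyl adduct of ring A (19-OTBS, 9-oxo, C7=C8; mixture at C1 and C2) | O=C1[C@@]2(C)C(O)C(C=O)C[C@](C)(CO[Si](C)(C)C(C)(C)C)[C@@H]2CC=C1C
F3 | step 5 | C1=C2 enal with the formyl group on C2 (19-OTBS, 9-oxo, C7=C8) | O=C1[C@@]2(C)C=C(C=O)C[C@](C)(CO[Si](C)(C)C(C)(C)C)[C@@H]2CC=C1C
F4 | step 5 | tert-butyldimethylsilyl ether of 10 | O=C1[C@@]2(C)C=CC[C@](C)(CO[Si](C)(C)C(C)(C)C)[C@@H]2CC=C1C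
F5 | step 10 | (S)-2,2-dimethyl-4-[3-(phenylsulfonyl)prop-1-en-2-yl]-1,3-dioxolane | C=C(CS(=O)(=O)c1ccccc1)[C@H]1COC(C)(C)O1
F6 | step 10 | C11 B-alkylcatecholborane of 12 (O19 as catechol borate) | O1c2ccccc2OB1C[C@@H]1[C@@]2(C)CCC[C@](C)(COB3Oc4ccccc4O3)[C@@H]2CC=C1C
F7 | step 12 | 8α-hydroxy-8β-methyl-9-ketone (7,8-dihydro-8α-hydroxy derivative of 11) | O=C1[C@@]2(C)CCC[C@](C)(CO)[C@@H]2CC[C@@]1(C)O
F8 | step 12 | 9(11)-methylidene-8α,19-diol | C=C1[C@@]2(C)CCC[C@](C)(CO)[C@@H]2CC[C@@]1(C)O
F9 | step 12 | C11 B-alkyl-9-BBN adduct of F8 (O19 as 9-BBN borinate) | C1CCC2CCCC1B2C[C@@H]1[C@@]2(C)CCC[C@](C)(COB3C4CCCC3CCC4)[C@@H]2CC[C@@]1(C)O
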